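**Plan**
- Retrosynthesis: cut the two isobutyrate esters, then the C2–CH2OH bond (Morita–Baylis–Hillman), then the side-chain bond between the methylene-bearing carbon and its CH2 neighbour (alkene–alkyne coupling), and last the ring bonds C2=C3 and C4–C5 of the cyclohexenone together.
- Enabling feature: in the cyclohex-2-enone ring C5 is β to the C1 carbonyl and C2=C3 is its α,β double bond. C3–C4 is therefore an acetaldehyde unit that can be inserted between C5 (Michael addition) and C2 (aldol condensation) of a four-carbon keto-alkene C5–C6–C1–C2.
- Forward: Knoevenagel acceptor → organocatalytic acetaldehyde Michael/aldol condensation/decarboxylation forms the only ring → alkyne unmasked → seven-carbon side chain (from 2-methylglycidol) joined by Ru-catalysed alkene–alkyne coupling → hydroxymethylation → double acylation.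
- Stereochemistry: ring C5 (R) from the catalyst-controlled Michael addition; the tertiary carbinol (R) from (S)-2-methylglycidol; the E-alkene from β-hydride elimination in the ruthenacycle.

Key step: step 2

Remark: both enantiomers of 2-methylglycidol and of α,α-diphenylprolinol trimethylsilyl ether, and 3-(trimethylsilyl)prop-2-ynal, are taken as commercially available.

**Route**

Step 1
Reactants: 1 3-(trimethylsilyl)prop-2-ynal; 2 tert-butyl 3-oxobutanoate (tert-butyl acetoacetate)
Product: 3 tert-butyl 2-acetyl-5-(trimethylsilyl)pent-2-en-4-ynoate (mixture of alkene isomers)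
Conditions: piperidine (cat.), AcOH (cat.), 4 Å MS, CH2Cl2, 0 °C
Reagents that add atoms: none
Why: Knoevenagel condensation of the non-enolisable ynal with the β-keto ester under piperidinium acetate catalysis should give the doubly activated four-carbon acceptor; the silyl cap keeps nucleophiles off the alkyne terminus and the alkene geometry is of no consequence for the next step.

Step 2
Reactants: 3 tert-butyl 2-acetyl-5-(trimethylsilyl)pent-2-en-4-ynoate; 4 acetaldehyde
Product: 7 (5R)-5-[(trimethylsilyl)ethynyl]cyclohex-2-en-1-one, via keto aldehyde 5 (not isolated), via keto ester 6 (not isolated)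
Conditions: α,α-diphenylprolinol trimethylsilyl ether (20 mol%, enantiomer chosen for (5R)-7), PhCO2H (20 mol%), MeCHO (10 equiv), 1,4-dioxane, 0 °C → rt; evaporate; TsOH·H2O (0.3 equiv), PhMe, 80 °C
Reagents that add atoms: none
Why: Acetaldehyde condenses with the secondary amine to an enamine, which adds through its unshielded face to the β-carbon of the doubly activated alkene of 3 (C4–C5 bond); hydrolysis releases the catalyst and δ-keto aldehyde 5. On warming with TsOH the enol of the acetyl group attacks the aldehyde in a 6-(enolendo)-exo-trig aldol closure, loss of water gives the C2=C3 enone of 6, and the tert-butyl ester falls to 2-methylpropene and a β-keto acid that decarboxylates to 7. The closest known reaction types are the enamine-catalysed Michael addition of aldehydes to alkylidene malonates, the use of acetaldehyde as enamine donor towards nitroalkenes, and the amine-catalysed Michael/aldol-condensation route from β-keto esters to 5-substituted cyclohex-2-enones, which passes through the same keto aldehyde. The only new stereocentre, C5, is set in the Michael event by the diphenyl(trimethylsilyloxy)methyl group of the catalyst; the enantiomer that furnishes the 5R product is the one used. The step needs 1,4- and not 1,6-addition, secured by the silyl cap on the alkyne terminus, and a single aldol regiochemistry, secured because every alternative enol/carbonyl pairing would close a four-membered ring. Excess acetaldehyde is evaporated before the acid is added so that it cannot condense with 5.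

Step 3
Reactants: 7 (5R)-5-[(trimethylsilyl)ethynyl]cyclohex-2-en-1-one
Product: 8 (5R)-5-ethynylcyclohex-2-en-1-one
Conditions: Bu4NF, AcOH, THF, 0 °C
Reagents that add atoms: none
Why: Fluoride-induced protodesilylation of the alkynylsilane, buffered with acetic acid so that the enone is not exposed to base; the C5 stereocentre is not α to the carbonyl and should be untouched.

Step 4
Reactants: 9 (S)-2-methylglycidol, [(2S)-2-methyloxiran-2-yl]methanol
Product: 10 (2R)-2-methylpent-4-ene-1,2-diol
Conditions: CH2=CHMgBr (3 equiv), CuI (10 mol%), THF, −30 → 0 °C; aq. NH4Cl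
Reagents that add atoms: vinylmagnesium bromide, C=C[Mg]Br
Why: Copper-catalysed Grignard opening of the 2,2-disubstituted epoxide at its unhindered CH2 terminus (the first equivalent of Grignard reagent deprotonates the hydroxyl group); the quaternary carbinol centre is not touched, so the (S)-epoxide gives the (R)-diol through a change of CIP priorities only.

Step 5
Reactants: 8 (5R)-5-ethynylcyclohex-2-en-1-one; 10 (2R)-2-methylpent-4-ene-1,2-diol
Product: 11 (5R)-5-[(4E,6R)-6,7-dihydroxy-6-methylhepta-1,4-dien-2-yl]cyclohex-2-en-1-one
Conditions: [CpRu(MeCN)3]PF6 (10 mol%), acetone, rt, 10 in slight excess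
Reagents that add atoms: none
Why: Ruthenium-catalysed alkene–alkyne coupling (formal intermolecular Alder-ene reaction): oxidative cyclisation to a ruthenacyclopentene, β-hydride elimination from the allylic CH2 of 10 and reductive elimination should give the branched 1,4-diene with the exocyclic methylene and the new E-alkene, with both stereocentres untouched.

Step 6
Reactants: 11 (5R)-5-[(4E,6R)-6,7-dihydroxy-6-methylhepta-1,4-dien-2-yl]cyclohex-2-en-1-one
Product: 12 (5R)-5-[(4E,6R)-6,7-dihydroxy-6-methylhepta-1,4-dien-2-yl]-2-(hydroxymethyl)cyclohex-2-en-1-one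
Conditions: 37% aq. HCHO, DMAP (20 mol%), THF, rt
Reagents that add atoms: formaldehyde, C=O
Why: Morita–Baylis–Hillman hydroxymethylation: DMAP adds to C3 of the enone, the enolate captures formaldehyde at C2 and the amine is expelled, a reaction type established for cyclohex-2-enones in aqueous medium; no stereocentre is formed or touched.

Step 7
Reactants: 12 (5R)-5-[(4E,6R)-6,7-dihydroxy-6-methylhepta-1,4-dien-2-yl]-2-(hydroxymethyl)cyclohex-2-en-1-one
Product: 13 (5R)-5-[(4E,6R)-6-hydroxy-6-methyl-7-(2-methylpropanoyloxy)hepta-1,4-dien-2-yl]-2-[(2-methylpropanoyloxy)methyl]cyclohex-2-en-1-one (CNP0536801.1)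
Conditions: i-PrCOCl (2.2 equiv), pyridine, CH2Cl2, −20 → 0 °C
Reagents that add atoms: 2-methylpropanoyl chloride (isobutyryl chloride), CC(C)C(=O)Cl
Why: Selective esterification of the two primary hydroxyl groups by the acid chloride at low temperature; the tertiary allylic alcohol is too hindered to be acylated without a nucleophilic catalyst.

**Compound list**
1 | 3-(trimethylsilyl)prop-2-ynal | C[Si](C)(C)C#CC=O | starting material
2 | tert-butyl 3-oxobutanoate | CC(=O)CC(=O)OC(C)(C)C | starting material
3 | tert-butyl 2-acetyl-5-(trimethylsilyl)pent-2-en-4-ynoate (alkene isomers) | CC(=O)C(=CC#C[Si](C)(C)C)C(=O)OC(C)(C)C | intermediate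
4 | acetaldehyde | CC=O | starting material
5 | tert-butyl (3R)-2-acetyl-3-(2-oxoethyl)-5-(trimethylsilyl)pent-4-ynoate (both C2 epimers) | C[Si](C)(C)C#C[C@@H](C(C(C)=O)C(=O)OC(C)(C)C)CC=O | intermediate
6 | tert-butyl (6R)-2-oxo-6-[(trimethylsilyl)ethynyl]cyclohex-3-ene-1-carboxylate (both C1 epimers) | C[Si](C)(C)C#C[C@@H]1CC=CC(=O)C1C(=O)OC(C)(C)C | intermediate
7 | (5R)-5-[(trimethylsilyl)ethynyl]cyclohex-2-en-1-one | C[Si](C)(C)C#C[C@@H]1CC=CC(=O)C1 | intermediate
8 | (5R)-5-ethynylcyclohex-2-en-1-one | C#C[C@@H]1CC=CC(=O)C1 | intermediate
9 | (S)-2-methylglycidol | C[C@]1(CO)CO1 | starting material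
10 | (2R)-2-methylpent-4-ene-1,2-diol | C=CC[C@@](C)(O)CO | intermediate
11 | (5R)-5-[(4E,6R)-6,7-dihydroxy-6-methylhepta-1,4-dien-2-yl]cyclohex-2-en-1-one | C=C(C/C=C/[C@@](C)(O)CO)[C@@H]1CC=CC(=O)C1 | intermediate
12 | (5R)-5-[(4E,6R)-6,7-dihydroxy-6-methylhepta-1,4-dien-2-yl]-2-(hydroxymethyl)cyclohex-2-en-1-one | C=C(C/C=C/[C@@](C)(O)CO)[C@@H]1CC=C(CO)C(=O)C1 | intermediate
13 | (5R)-5-[(4E,6R)-6-hydroxy-6-methyl-7-(2-methylpropanoyloxy)hepta-1,4-dien-2-yl]-2-[(2-methylpropanoyloxy)methyl]cyclohex-2-en-1-one | C=C(C/C=C/[C@@](C)(O)COC(=O)C(C)C)[C@@H]1CC=C(COC(=O)C(C)C)C(=O)C1 | target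

**Count**
Total steps: 7. Longest linear sequence: 6 (steps 1, 2, 3, 5, 6, 7).

**Steps most likely to fail**

Step 2. The enamine addition may be slow or poorly face-selective with the slim alkynyl substituent, and the amine may exchange the alkylidene group of 3 with acetaldehyde by retro-Knoevenagel reaction. The fallback sets out from 1 and 2 and comes back at 7. Wittig olefination of 1 with (triphenylphosphoranylidene)acetaldehyde (PhMe, rt) gives (2E)-5-(trimethylsilyl)pent-2-en-4-ynal F1. β-Keto ester 2 is then added to the iminium ion of this enal formed with (S)-α,α-diphenylprolinol trimethylsilyl ether (PhMe, rt), the enantiomer that the face-shielding model predicts for the 5R series. This gives the same keto aldehyde 5, and TsOH in toluene at 80 °C takes 5 through 6 to 7. This is the established iminium-mode Michael/aldol-condensation route to 5-substituted cyclohex-2-enones; it moves the stereo-determining event to a β-keto ester donor and an enal acceptor.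

Step 5. Ruthenacycle formation may favour the linear regiochemistry because the alkyne is α-branched, and the 1,2-diol may sequester the cationic catalyst. The fallback sets out from 8 and 9 and comes back at 11. Markovnikov addition of HI made in the flask (NaI, Me3SiCl, H2O, MeCN, 0 °C; Et3N work-up to reverse any iodide addition to the enone) gives (5R)-5-(1-iodoethenyl)cyclohex-2-en-1-one F2. Stille coupling with allyltributylstannane (Pd(PPh3)4, CuI, DMF, rt) gives (5R)-5-(penta-1,4-dien-2-yl)cyclohex-2-en-1-one F3. Separately, one-carbon homologation of epoxide 9 with dimethylsulfonium methylide (trimethylsulfonium iodide, n-BuLi, THF, −10 °C → rt) gives (2R)-2-methylbut-3-ene-1,2-diol F4. Cross-metathesis of the monosubstituted alkene of the diene with this hindered vinyl carbinol (second-generation Grubbs catalyst, CH2Cl2, 40 °C) should give 11 as the E-isomer.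

Step 6. Hydroxymethylation may stall or be overtaken by oligomerisation of the formaldehyde adduct on this polyfunctional enone. The fallback sets out from 11 and comes back at 12. α-Iodination of the enone (I2, pyridine, CH2Cl2, rt) gives (5R)-5-[(4E,6R)-6,7-dihydroxy-6-methylhepta-1,4-dien-2-yl]-2-iodocyclohex-2-en-1-one F5. Stille coupling with (tributylstannyl)methanol (Pd(PPh3)4, 1,4-dioxane, 80 °C) gives 12.

**Further compounds**
F1 | step 2 | (2E)-5-(trimethylsilyl)pent-2-en-4-ynal | C[Si](C)(C)C#C/C=C/C=O
F2 | step 5 | (5R)-5-(1-iodoethenyl)cyclohex-2-en-1-one | C=C(I)[C@@H]1CC=CC(=O)C1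
F3 | step 5 | (5R)-5-(penta-1,4-dien-2-yl)cyclohex-2-en-1-one | C=CCC(=C)[C@@H]1CC=CC(=O)C1
F4 | step 5 | (2R)-2-methylbut-3-ene-1,2-diol | C=C[C@@](C)(O)CO
F5 | step 6 | (5R)-5-[(4E,6R)-6,7-dihydroxy-6-methylhepta-1,4-dien-2-yl]-2-iodocyclohex-2-en-1-one | C=C(C/C=C/[C@@](C)(O)CO)[C@@H]1CC=C(I)C(=O)C1
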